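The route rests on opening the oxolane ring (O, C7, C8, C9, C10) that bridges the ten-membered carbocycle (germacranolide numbering), at C9–C10 and O–C7. The key step exploits two latent polarities of this ring: C9 lies next to a C8 carbonyl, and C7 is the β-carbon of the C11–C12 lactone enoate, whose C13 can carry a leaving group. The precursor is therefore a seco butenolide with a bromoacetyl group on C7, an acetoxymethyl group on C11 and a 1,2-diketone (C1, C10) at the end of the epoxide chain. In one operation SmI2 closes the carbocycle by a Reformatsky aldol addition and the oxolane by SN2′ attack of the new alkoxide, which also unveils the methylene lactone.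

Key step: step 11

Remark: atoms are numbered as in germacranolides (C1 ring ketone, C4–C5 epoxide with C15 on C4, C6 lactone CH–O, C7 spiro carbon, C8 ester carbinol, C9 CH2, C10 ether carbon with C14, C11=C13 methylene, C12 lactone carbonyl); "exo" means the face of the oxolane next to the ether bridge and away from the six-carbon bridge C1–C6, which is where the SMILES places the C8 ester.

Step 1
Reactants: 1 nerol
Product: 2 [(2S,3R)-3-methyl-3-(4-methylpent-3-en-1-yl)oxiran-2-yl]methanol
Conditions: Ti(OiPr)4 (cat.), L-(+)-diethyl tartrate (cat.), t-BuOOH, 4 Å MS, CH2Cl2, −20 °C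
Reagents that add atoms: tert-butyl hydroperoxide CC(C)(C)OO
Why: Katsuki–Sharpless asymmetric epoxidation, in which the allylic hydroxyl anchors the alkene on the titanium tartrate complex and the L-(+)-tartrate delivers oxygen to the face of the (Z)-alkene that gives the (2S,3R)-epoxide, which sets C4 and C5 and leaves the remote alkene untouched.

Step 2
Reactants: 2 [(2S,3R)-3-methyl-3-(4-methylpent-3-en-1-yl)oxiran-2-yl]methanol
Product: 4 3-[(2R,3S)-3-(hydroxymethyl)-2-methyloxiran-2-yl]propanal, via ozonide 3 (not isolated)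
Conditions: O3, CH2Cl2, −78 °C; then PPh3, −78 °C → rt
Reagents that add atoms: ozone [O-][O+]=O
Why: Ozonolysis with reductive work-up cleaves the only C=C bond to the C1 aldehyde and acetone, while the epoxide and the alcohol are inert to ozone at −78 °C and no stereocenter is touched.

Step 3
Reactants: 4 3-[(2R,3S)-3-(hydroxymethyl)-2-methyloxiran-2-yl]propanal
Product: 5 [(2S,3R)-3-(but-3-yn-1-yl)-3-methyloxiran-2-yl]methanol
Conditions: dimethyl (1-diazo-2-oxopropyl)phosphonate, K2CO3, MeOH, 0 °C → rt
Reagents that add atoms: dimethyl (1-diazo-2-oxopropyl)phosphonate CC(=O)C(=[N+]=[N-])P(=O)(OC)OC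
Why: Seyferth–Gilbert homologation in its Ohira–Bestmann form, in which methanolysis frees the diazomethylphosphonate anion that converts the aldehyde into the terminal alkyne (C10 is added) under conditions mild enough for the epoxy alcohol.

Step 4
Reactants: 5 [(2S,3R)-3-(but-3-yn-1-yl)-3-methyloxiran-2-yl]methanol
Product: 7 [(2S,3R)-3-methyl-3-(pent-3-yn-1-yl)oxiran-2-yl]methanol, via dilithio alkoxide acetylide 6 (not isolated)
Conditions: n-BuLi (2.1 equiv), THF, −78 °C; MeI, −78 → 0 °C; H2O
Reagents that add atoms: iodomethane CI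
Why: Alkylation of a lithium acetylide, in which the second equivalent of base forms the acetylide and this carbon nucleophile reacts with MeI far faster than the lithium alkoxide, so that C14 is added and the 2-butynyl terminus stands as a masked 1,2-diketone.

Step 5
Reactants: 7 [(2S,3R)-3-methyl-3-(pent-3-yn-1-yl)oxiran-2-yl]methanol
Product: 8 (2R,3R)-3-methyl-3-(pent-3-yn-1-yl)oxirane-2-carbaldehyde
Conditions: TEMPO (cat.), PhI(OAc)2, CH2Cl2, rt
Reagents that add atoms: none
Why: Oxoammonium (TEMPO) oxidation with PhI(OAc)2 as terminal oxidant stops at the aldehyde, is a standard way from 2,3-epoxy alcohols to epoxy aldehydes and leaves the alkyne and the configuration at C5 untouched.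

Step 6
Reactants: 8 (2R,3R)-3-methyl-3-(pent-3-yn-1-yl)oxirane-2-carbaldehyde; 9 methyl propiolate
Product: 11 methyl (4S)-4-hydroxy-4-[(2S,3R)-3-methyl-3-(pent-3-yn-1-yl)oxiran-2-yl]but-2-ynoate, via lithium methyl propiolate 10 (not isolated)
Conditions: 9, LiHMDS, THF, −78 °C; then 8, −78 °C; aq. NH4Cl
Reagents that add atoms: none
Why: 1,2-Addition of a lithium acetylide to an α,β-epoxy aldehyde without chelation follows the Felkin–Anh polar model, so the nucleophile should enter anti to the epoxide C–O bond and give mainly the anti epoxy alcohol with the C6 configuration of the target, the syn isomer being removed by chromatography.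

Step 7
Reactants: 11 methyl (4S)-4-hydroxy-4-[(2S,3R)-3-methyl-3-(pent-3-yn-1-yl)oxiran-2-yl]but-2-ynoate; 12 ethyl vinyl ether
Product: 16 (5S)-4-(1-ethoxyethenyl)-3-(hydroxymethyl)-5-[(2S,3R)-3-methyl-3-(pent-3-yn-1-yl)oxiran-2-yl]furan-2(5H)-one, via 1-ethoxyvinyllithium 13 (not isolated), via lithium bis(1-ethoxyvinyl)cuprate 14 (not isolated), via open-chain dilithium dialkoxide 15 (not isolated)
Conditions: 12, t-BuLi, THF, −78 → 0 °C; CuBr·SMe2, −78 °C; 11 (to 2.5 equiv of cuprate), −78 °C; CH2O (gas, from paraformaldehyde), −78 → −20 °C; aq. NH4Cl/NH3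
Reagents that add atoms: formaldehyde C=O
Why: Conjugate addition of an α-alkoxyvinyl cuprate (a masked acetyl anion) to the ynoate places C8 on C7 by syn addition, the α-cuprio enoate is trapped by formaldehyde at C11 (tandem conjugate addition–aldol) and the C6 alkoxide, now cis to the ester, lactonises, so the fully substituted butenolide forms without a new stereocenter.

Step 8
Reactants: 16 (5S)-4-(1-ethoxyethenyl)-3-(hydroxymethyl)-5-[(2S,3R)-3-methyl-3-(pent-3-yn-1-yl)oxiran-2-yl]furan-2(5H)-one
Product: 17 [(5S)-4-(1-ethoxyethenyl)-5-[(2S,3R)-3-methyl-3-(pent-3-yn-1-yl)oxiran-2-yl]-2-oxo-2,5-dihydrofuran-3-yl]methyl acetate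
Conditions: Ac2O, pyridine, DMAP (cat.), CH2Cl2, 0 °C
Reagents that add atoms: acetic anhydride CC(=O)OC(C)=O
Why: DMAP-catalysed acylation of the primary allylic alcohol installs the acetate that serves as leaving group at C13 later.

Step 9
Reactants: 17 [(5S)-4-(1-ethoxyethenyl)-5-[(2S,3R)-3-methyl-3-(pent-3-yn-1-yl)oxiran-2-yl]-2-oxo-2,5-dihydrofuran-3-yl]methyl acetate
Product: 18 [(5S)-4-(bromoacetyl)-5-[(2S,3R)-3-methyl-3-(pent-3-yn-1-yl)oxiran-2-yl]-2-oxo-2,5-dihydrofuran-3-yl]methyl acetate
Conditions: NBS, THF/H2O, 0 °C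
Reagents that add atoms: N-bromosuccinimide O=C1CCC(=O)N1Br; water O
Why: Bromination of an enol ether in water (bromohydrin-type addition followed by loss of ethanol) gives the bromomethyl ketone regiospecifically at C9, because the electron-rich enol ether reacts far faster with NBS than the alkyne or the acceptor-substituted butenolide alkene.

Step 10
Reactants: 18 [(5S)-4-(bromoacetyl)-5-[(2S,3R)-3-methyl-3-(pent-3-yn-1-yl)oxiran-2-yl]-2-oxo-2,5-dihydrofuran-3-yl]methyl acetate
Product: 19 [(5S)-4-(bromoacetyl)-5-[(2S,3R)-3-(3,4-dioxopentyl)-3-methyloxiran-2-yl]-2-oxo-2,5-dihydrofuran-3-yl]methyl acetate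
Conditions: RuO2·xH2O (cat.), NaIO4, EtOAc/MeCN/H2O, 0 °C → rt
Reagents that add atoms: sodium periodate [Na+].[O-]I(=O)(=O)=O
Why: RuO4 oxidation of an internal alkyne (RuO2/NaIO4) gives the 1,2-diketone directly, the dialkyl alkyne being oxidised faster than the tetrasubstituted, doubly acceptor-substituted butenolide alkene, and the neutral medium spares the base-sensitive C6–H and the epoxide.

Step 11
Reactants: 19 [(5S)-4-(bromoacetyl)-5-[(2S,3R)-3-(3,4-dioxopentyl)-3-methyloxiran-2-yl]-2-oxo-2,5-dihydrofuran-3-yl]methyl acetate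
Product: 21 (4R,5S,6R,7R,10R)-4,5:7,10-diepoxy-1,8-dioxogermacr-11(13)-en-12,6-olide, via samarium aldolate 20 (not isolated)
Conditions: SmI2 (2.2 equiv, slow addition), THF (0.003 M), −78 → −20 °C; pH 7 buffer
Reagents that add atoms: none
Why: SmI2 cleaves the C9–Br bond by two-electron reduction to a trivalent samarium enolate, which adds to the acetyl carbonyl C10 of the 1,2-diketone (Reformatsky-type aldol) to give aldolate 20, whose alkoxide then attacks C7, the β-carbon of the butenolide, with loss of acetate from C13 (SN2′ by addition–elimination), so that the reversible aldol step is pulled forward and the methylene lactone appears. The closest known reaction types are the SmI2-promoted intramolecular Reformatsky reaction used to close medium and large rings and the SN2′ etherification of 2-(acetoxymethyl)enoates by alkoxides. The ten-membered carbocycle closes in a 10-(enolendo)-exo-trig aldol addition and the oxolane in a 5-exo-trig conjugate addition followed by β-elimination. C7 is controlled by C6, because the ten-membered ring leaves the butenolide on the face that carries C5 and the alkoxide can therefore reach C7 only from that face (new C–O bond cis to C5), and C10 is then dictated by the bridge, since only the aldolate epimer whose oxygen points to this face can close while the other returns by retro-aldol. The step needs attack at C10 and not at C1 (the acetyl carbonyl is the less hindered one and leads to the ten- and not the nine-membered ring), attack of oxygen at C7 and not at C11 or C13 (5-exo against 6-endo or 7-exo, and only the C7 adduct can expel acetate) and reduction of the C–Br bond before the diketone (the conjugated α-bromoketone is the best electron acceptor, and an enediolate formed from the diketone would be alkylated by the bromoketone at C9 to the same aldolate). Slow addition of SmI2 to a dilute solution at −78 °C is chosen to hold back intermolecular aldol addition and over-reduction.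

Step 12
Reactants: 21 (4R,5S,6R,7R,10R)-4,5:7,10-diepoxy-1,8-dioxogermacr-11(13)-en-12,6-olide
Product: 22 (4R,5S,6R,7S,8R,10R)-4,5:7,10-diepoxy-8-hydroxy-1-oxogermacr-11(13)-en-12,6-olide (8-endo alcohol)
Conditions: NaBH4, CeCl3·7H2O, MeOH, −78 °C
Reagents that add atoms: none
Why: Luche reduction, in which the strained five-membered-ring ketone C8 reacts much faster than the ten-membered-ring ketone C1 and CeCl3 suppresses conjugate reduction of the methylene lactone, and in which hydride should enter C8 from the exo face next to the ether bridge (away from the six-carbon bridge and the lactone) and so give the endo, (8R)-alcohol.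

Step 13
Reactants: 22 (4R,5S,6R,7S,8R,10R)-4,5:7,10-diepoxy-8-hydroxy-1-oxogermacr-11(13)-en-12,6-olide; 23 methacrylic acid
Product: 24 (4R,5S,6R,7S,8S,10R)-4,5:7,10-diepoxy-1-oxo-12,6-olidogermacr-11(13)-en-8-yl 2-methylprop-2-enoate (CNP0241021.1)
Conditions: PPh3, DIAD, toluene, 0 °C → rt
Reagents that add atoms: none
Why: Mitsunobu esterification, in which methacrylate displaces the oxyphosphonium group from the open exo face with inversion at C8 and so gives the (8S)-ester of the target directly.

Compound list
1 | nerol, (2Z)-3,7-dimethylocta-2,6-dien-1-ol | CC(C)=CCC/C(C)=C\CO | starting material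
2 | [(2S,3R)-3-methyl-3-(4-methylpent-3-en-1-yl)oxiran-2-yl]methanol | OC[C@@H]1O[C@]1(C)CCC=C(C)C | intermediate
3 | ozonide (1,2,4-trioxolane) of 2, both epimers at the trioxolane CH | OC[C@@H]1O[C@]1(C)CCC2OOC(C)(C)O2 | intermediate
4 | 3-[(2R,3S)-3-(hydroxymethyl)-2-methyloxiran-2-yl]propanal | OC[C@@H]1O[C@]1(C)CCC=O | intermediate
5 | [(2S,3R)-3-(but-3-yn-1-yl)-3-methyloxiran-2-yl]methanol | OC[C@@H]1O[C@]1(C)CCC#C | intermediate
6 | dilithio derivative of 5 (lithium alkoxide and lithium acetylide) | [Li]OC[C@@H]1O[C@]1(C)CCC#C[Li] | intermediate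
7 | [(2S,3R)-3-methyl-3-(pent-3-yn-1-yl)oxiran-2-yl]methanol | OC[C@@H]1O[C@]1(C)CCC#CC | intermediate
8 | (2R,3R)-3-methyl-3-(pent-3-yn-1-yl)oxirane-2-carbaldehyde | O=C[C@@H]1O[C@]1(C)CCC#CC | intermediate
9 | methyl propiolate | C#CC(=O)OC | starting material
10 | lithium methyl propiolate, LiC≡CCO2Me | [Li]C#CC(=O)OC | intermediate
11 | methyl (4S)-4-hydroxy-4-[(2S,3R)-3-methyl-3-(pent-3-yn-1-yl)oxiran-2-yl]but-2-ynoate | COC(=O)C#C[C@H](O)[C@@H]1O[C@]1(C)CCC#CC | intermediate
12 | ethyl vinyl ether | C=COCC | starting material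
13 | 1-ethoxyvinyllithium, LiC(OEt)=CH2 | [Li]C(=C)OCC | intermediate
14 | lithium bis(1-ethoxyvinyl)cuprate, LiCu[C(OEt)=CH2]2 | [Li+].CCOC(=C)[Cu-]C(=C)OCC | intermediate
15 | dilithium dialkoxide of methyl (2E,4S)-3-(1-ethoxyethenyl)-4-hydroxy-2-(hydroxymethyl)-4-[(2S,3R)-3-methyl-3-(pent-3-yn-1-yl)oxiran-2-yl]but-2-enoate | COC(=O)/C(CO[Li])=C(/C(=C)OCC)[C@H](O[Li])[C@@H]1O[C@]1(C)CCC#CC | intermediate
16 | (5S)-4-(1-ethoxyethenyl)-3-(hydroxymethyl)-5-[(2S,3R)-3-methyl-3-(pent-3-yn-1-yl)oxiran-2-yl]furan-2(5H)-one | CCOC(=C)C1=C(CO)C(=O)O[C@@H]1[C@@H]2O[C@]2(C)CCC#CC | intermediate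
17 | [(5S)-4-(1-ethoxyethenyl)-5-[(2S,3R)-3-methyl-3-(pent-3-yn-1-yl)oxiran-2-yl]-2-oxo-2,5-dihydrofuran-3-yl]methyl acetate | CCOC(=C)C1=C(COC(C)=O)C(=O)O[C@@H]1[C@@H]2O[C@]2(C)CCC#CC | intermediate
18 | [(5S)-4-(bromoacetyl)-5-[(2S,3R)-3-methyl-3-(pent-3-yn-1-yl)oxiran-2-yl]-2-oxo-2,5-dihydrofuran-3-yl]methyl acetate | BrCC(=O)C1=C(COC(C)=O)C(=O)O[C@@H]1[C@@H]2O[C@]2(C)CCC#CC | intermediate
19 | [(5S)-4-(bromoacetyl)-5-[(2S,3R)-3-(3,4-dioxopentyl)-3-methyloxiran-2-yl]-2-oxo-2,5-dihydrofuran-3-yl]methyl acetate | BrCC(=O)C1=C(COC(C)=O)C(=O)O[C@@H]1[C@@H]2O[C@]2(C)CCC(=O)C(C)=O | intermediate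
20 | samarium aldolate: ten-membered C9–C10 aldol adduct of 19 as its trivalent samarium alkoxide (C10–O–SmI2; 4R,5S,6S,10R) | C[C@@]1(O[Sm](I)I)CC(=O)C2=C(COC(C)=O)C(=O)O[C@@H]2[C@@H]3O[C@]3(C)CCC1=O | intermediate
21 | (4R,5S,6R,7R,10R)-4,5:7,10-diepoxy-1,8-dioxogermacr-11(13)-en-12,6-olide | O=C1C[C@@]2(C)O[C@@]13C(=C)C(=O)O[C@@H]3[C@@H]1O[C@]1(C)CCC2=O | intermediate
22 | (4R,5S,6R,7S,8R,10R)-4,5:7,10-diepoxy-8-hydroxy-1-oxogermacr-11(13)-en-12,6-olide | O[C@@H]1C[C@@]2(C)O[C@@]13C(=C)C(=O)O[C@@H]3[C@@H]1O[C@]1(C)CCC2=O | intermediate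
23 | methacrylic acid | CC(=C)C(=O)O | starting material
24 | (4R,5S,6R,7S,8S,10R)-4,5:7,10-diepoxy-1-oxo-12,6-olidogermacr-11(13)-en-8-yl 2-methylprop-2-enoate (CNP0241021.1) | C=C(C)C(=O)O[C@H]1C[C@@]2(C)O[C@@]13C(=C)C(=O)O[C@@H]3[C@@H]1O[C@]1(C)CCC2=O | target

Total step count: 13. Longest linear sequence: 13 steps (from nerol 1).

Steps most likely to fail

Step 11 (key step). The samarium enolate may be protonated or may add intermolecularly before the strained ten-membered ring closes, or the 1,2-diketone may be reduced ahead of the bromoketone. The fallback sets out from 19 and comes back at 21, and makes the two bonds in separate known reactions. Reductive silylation of the bromoketone (Zn, Me3SiCl, THF/MeCN, 0 °C) should give the trimethylsilyl enol ether F1. A Mukaiyama aldol addition under high dilution, with the diketone held as a chelate by a Lewis acid (Cu(OTf)2/bis(oxazoline), CH2Cl2, −78 °C, then dilute acid), should give the isolated ten-membered aldol F2. A Tsuji–Trost allylic etherification (Pd(PPh3)4, a zerovalent palladium catalyst, THF, rt) should then close the oxolane at C7 with loss of acetate to give 21.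

Step 7. The alkenylcopper intermediate may be protonated, or may lose its geometry through the allenolate, before formaldehyde traps it, so that hydroxymethylation or lactonisation fails. The fallback sets out from 11 and comes back at 16. The same cuprate addition would be quenched with iodine at −78 °C, the fastest trap for alkenylcopper species, which after lactonisation should give the 3-iodobutenolide F3. A Stille coupling with (tributylstannyl)methanol (Pd(PPh3)4, dioxane, 80 °C) would then put the hydroxymethyl group on C11 and give 16.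

Step 13. Displacement at C8, which is flanked by the fully substituted C7, may be too slow under Mitsunobu conditions, so that elimination toward C9 or recovery of the alcohol results. The fallback sets out from 22 and comes back at 24. The alcohol would be converted into the discrete endo triflate F4 (Tf2O, pyridine, CH2Cl2, −20 °C), and this would be displaced from the exo face with cesium methacrylate (18-crown-6, toluene, rt to 50 °C), as in carboxylate inversions of hindered carbohydrate triflates, to give 24 with inversion.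

Further compounds
F1 | step 11 | [(5S)-5-[(2S,3R)-3-(3,4-dioxopentyl)-3-methyloxiran-2-yl]-2-oxo-4-[1-(trimethylsilyloxy)ethenyl]-2,5-dihydrofuran-3-yl]methyl acetate | C=C(O[Si](C)(C)C)C1=C(COC(C)=O)C(=O)O[C@@H]1[C@@H]2O[C@]2(C)CCC(=O)C(C)=O
F2 | step 11 | ten-membered aldol, free tertiary alcohol corresponding to 20 (4R,5S,6S,10R) | C[C@@]1(O)CC(=O)C2=C(COC(C)=O)C(=O)O[C@@H]2[C@@H]3O[C@]3(C)CCC1=O
F3 | step 7 | (5S)-4-(1-ethoxyethenyl)-3-iodo-5-[(2S,3R)-3-methyl-3-(pent-3-yn-1-yl)oxiran-2-yl]furan-2(5H)-one | CCOC(=C)C1=C(I)C(=O)O[C@@H]1[C@@H]2O[C@]2(C)CCC#CC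
F4 | step 13 | 8-endo trifluoromethanesulfonate of 22 | O=S(=O)(O[C@@H]1C[C@@]2(C)O[C@@]13C(=C)C(=O)O[C@@H]3[C@@H]1O[C@]1(C)CCC2=O)C(F)(F)F
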